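## Retrosynthetic overview

1. Labdane numbering is used: ring A = C1–C5/C10, ring B = C5–C10, ring C = oxolane O/C9/C11/C12/C13, ring D = lactone C13/C14/C15(=O)/O/C16. The plan rests on the C9–C10 bond, which joins the spiro ether carbon C9 (rings B and C) to the methyl-bearing quaternary C10 (rings A and B).
2. Target 36 ⇒ C5=C6 alkene 28. The 6-ketone comes from α-face hydroboration and oxidation, and the 7β-hydroxyl from Rubottom oxidation and equilibration.
3. 28 ⇒ C9 methyl ketal 25. Ionisation to a cyclic oxocarbenium ion and attack by the C5=C10 alkene makes C9–C10, closes ring B and sets C9 and C10.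
4. 25 ⇒ alkynyl hydroxy lactone 23 (gold 5-endo-dig ketalisation closes ring C) ⇒ propargylic bromide 17 + (R)-malic acid dioxolanone 19 (sets C13; reduction and lactonisation close ring D).
5. 17 ⇒ β-cyclogeranyl sulfone 4 (ring A, from β-cyclocitral) + iodide 8 (C8, from methyl (S)-3-hydroxy-2-methylpropanoate). Ring order: A (bought), D, C, B.

Key step: step 18

Remark on the chemistry: the hydroxy ester is used as its (S)-enantiomer. The iodide must be the silyl ether of the reduced ester, because a β-iodo ester would eliminate to methacrylate under the sulfonyl carbanion and lose C8. In that form the former ester carbon becomes C7 and the former carbinol carbon becomes C9, which maps (S) onto 8R.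

Remark on the chemistry: once ring D is in place, no amide or alkoxide base is used in the main route. A lactone enolate can expel the C13–O bond (retro-oxa-Michael) and erase C13, so the C7 oxygen is introduced through a silyl enol ether.

## Route

Step 1
Reactants: 1 β-cyclocitral
Product: 2 β-cyclogeraniol
Conditions: NaBH4, MeOH, 0 °C
Reagents that add atoms: none
Why: Borohydride 1,2-reduction of an enal, in which the carbonyl carbon is the only accessible electrophilic site because the β-carbon is fully substituted, and no stereocenter is formed.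

Step 2
Reactants: 2 β-cyclogeraniol
Product: 3 β-cyclogeranyl bromide
Conditions: PBr3 (0.4 equiv), pyridine (cat.), Et2O, −10 to 0 °C
Reagents that add atoms: phosphorus tribromide, BrP(Br)Br
Why: Conversion of a primary allylic alcohol into the bromide with PBr3 (SN2 displacement of a phosphite leaving group) occurs without allylic transposition because the other allyl terminus (C10) is fully substituted, and the labile bromide is used directly.

Step 3
Reactants: 3 β-cyclogeranyl bromide
Product: 4 β-cyclogeranyl phenyl sulfone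
Conditions: PhSO2Na, DMF, rt
Reagents that add atoms: sodium benzenesulfinate, [Na+].[O-]S(=O)c1ccccc1
Why: SN2 S-alkylation of the ambident benzenesulfinate anion by a soft allylic bromide in a dipolar aprotic solvent is the standard route to allylic sulfones and gives a stable precursor of the C6 nucleophile.

Step 4
Reactants: 5 methyl (S)-3-hydroxy-2-methylpropanoate
Product: 6 methyl (S)-3-(tert-butyldimethylsilyloxy)-2-methylpropanoate
Conditions: TBSCl, imidazole, CH2Cl2, 0 °C to rt
Reagents that add atoms: tert-butyldimethylsilyl chloride, CC(C)(C)[Si](C)(C)Cl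
Why: Imidazole-mediated silylation of a primary alcohol is mild enough to leave the enolisable α-stereocenter (the future C8) untouched.

Step 5
Reactants: 6 methyl (S)-3-(tert-butyldimethylsilyloxy)-2-methylpropanoate
Product: 7 (R)-3-(tert-butyldimethylsilyloxy)-2-methylpropan-1-ol
Conditions: DIBAL-H (2.5 equiv), CH2Cl2, −78 to −20 °C; aq. sodium potassium tartrate
Reagents that add atoms: none
Why: Exhaustive DIBAL-H reduction of the ester to the primary alcohol passes through the aldehyde only as its aluminium hemiacetal, so the adjacent stereocenter is not epimerised and the silyl ether survives.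

Step 6
Reactants: 7 (R)-3-(tert-butyldimethylsilyloxy)-2-methylpropan-1-ol
Product: 8 (S)-tert-butyl(3-iodo-2-methylpropoxy)dimethylsilane
Conditions: I2, PPh3, imidazole, CH2Cl2, 0 °C
Reagents that add atoms: iodine, II
Why: Appel-type iodination (Garegg–Samuelsson conditions) replaces the primary hydroxyl by SN2 attack of iodide on the alkoxyphosphonium salt and does not involve the stereocenter, whose descriptor changes to S only through the priority rules.

Step 7
Reactants: 4 β-cyclogeranyl phenyl sulfone; 8 (S)-tert-butyl(3-iodo-2-methylpropoxy)dimethylsilane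
Product: 10 C6-phenylsulfonyl silyl ether (8R; both C6 epimers), via lithiated sulfone 9 (not isolated)
Conditions: n-BuLi, THF–DMPU, −78 °C; then 8, −78 °C to rt
Reagents that add atoms: none
Why: Alkylation of an α-sulfonyl carbanion with a primary iodide (Julia-type fragment coupling) forms C6–C7, the silyl ether iodide offers no acidic α-hydrogen for β-elimination so that C8 is carried through intact, and the new C6 center is removed in the next step.

Step 8
Reactants: 10 C6-phenylsulfonyl silyl ether
Product: 11 silyl ether of (2R)-2-methyl-4-(2,6,6-trimethylcyclohex-1-en-1-yl)butan-1-ol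
Conditions: 6% Na(Hg), Na2HPO4, MeOH–THF, −20 to 0 °C
Reagents that add atoms: none
Why: Reductive desulfonylation by electron transfer from sodium amalgam gives an allyl anion that is protonated at its less substituted and more accessible C6 terminus, which keeps the thermodynamically preferred tetrasubstituted C5=C10 alkene in ring A.

Step 9
Reactants: 11 silyl ether of (2R)-2-methyl-4-(2,6,6-trimethylcyclohex-1-en-1-yl)butan-1-ol
Product: 12 (2R)-2-methyl-4-(2,6,6-trimethylcyclohex-1-en-1-yl)butan-1-ol
Conditions: TBAF, THF, rt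
Reagents that add atoms: none
Why: Fluoride-induced cleavage of the Si–O bond is orthogonal to the alkene and does not touch C8.

Step 10
Reactants: 12 (2R)-2-methyl-4-(2,6,6-trimethylcyclohex-1-en-1-yl)butan-1-ol
Product: 13 (2R)-2-methyl-4-(2,6,6-trimethylcyclohex-1-en-1-yl)butanal
Conditions: Dess–Martin periodinane, NaHCO3, CH2Cl2, 0 °C to rt
Reagents that add atoms: none
Why: Dess–Martin oxidation under bicarbonate buffering stops at the aldehyde and is non-basic enough to preserve the α-methyl stereocenter, the aldehyde being used without storage.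

Step 11
Reactants: 13 (2R)-2-methyl-4-(2,6,6-trimethylcyclohex-1-en-1-yl)butanal
Product: 14 2-[(3R)-5,5-dibromo-3-methylpent-4-en-1-yl]-1,3,3-trimethylcyclohex-1-ene
Conditions: CBr4, PPh3, CH2Cl2, 0 °C
Reagents that add atoms: carbon tetrabromide, BrC(Br)(Br)Br
Why: First stage of the Corey–Fuchs homologation (Wittig-type dibromomethylenation with Ph3P=CBr2), which runs under essentially neutral conditions and therefore avoids epimerisation at C8.

Step 12
Reactants: 14 2-[(3R)-5,5-dibromo-3-methylpent-4-en-1-yl]-1,3,3-trimethylcyclohex-1-ene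
Product: 16 (4R)-4-methyl-6-(2,6,6-trimethylcyclohex-1-en-1-yl)hex-2-yn-1-ol, via lithium acetylide 15 (not isolated)
Conditions: n-BuLi (2.2 equiv), THF, −78 °C; then (CH2O)n, −78 °C to rt
Reagents that add atoms: formaldehyde (as paraformaldehyde), C=O
Why: Second stage of the Corey–Fuchs sequence, in which bromine–lithium exchange and Fritsch–Buttenberg–Wiechell rearrangement give the lithium acetylide (C9≡C11), whose addition to formaldehyde installs C12.

Step 13
Reactants: 16 (4R)-4-methyl-6-(2,6,6-trimethylcyclohex-1-en-1-yl)hex-2-yn-1-ol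
Product: 17 2-[(3R)-6-bromo-3-methylhex-4-yn-1-yl]-1,3,3-trimethylcyclohex-1-ene
Conditions: CBr4, PPh3, CH2Cl2, −20 to 0 °C
Reagents that add atoms: carbon tetrabromide, BrC(Br)(Br)Br
Why: Appel bromination of the propargylic alcohol proceeds by SN2 displacement under neutral conditions and tolerates the alkyne and the ring-A alkene.

Step 14
Reactants: 18 (R)-malic acid
Product: 19 [(2R,4R)-2-tert-butyl-5-oxo-1,3-dioxolan-4-yl]acetic acid (cis)
Conditions: t-BuCHO, p-TsOH (cat.), H2SO4 (cat.), pentane, reflux (Dean–Stark); recrystallisation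
Reagents that add atoms: pivalaldehyde, CC(C)(C)C=O
Why: Acid-catalysed acetalisation of the α-hydroxy acid unit with pivalaldehyde forms the five-membered dioxolanone in preference to the six-membered dioxanone, the new acetal center being set cis to the side chain under thermodynamic control and upgraded by crystallisation (first stage of self-regeneration of stereocenters).

Step 15
Reactants: 19 [(2R,4R)-2-tert-butyl-5-oxo-1,3-dioxolan-4-yl]acetic acid (slight excess); 17 2-[(3R)-6-bromo-3-methylhex-4-yn-1-yl]-1,3,3-trimethylcyclohex-1-ene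
Product: 21 C13-alkylated dioxolanone acid (2R,4R; 8R), via dilithium enolate carboxylate 20 (not isolated)
Conditions: LiHMDS (2.2 equiv per 19), THF, −78 °C; then 17, −78 to −20 °C; 1 M HCl work-up
Reagents that add atoms: none
Why: Alkylation of the dioxolanone enolate under the self-regeneration-of-stereocenters principle, in which the carboxylic acid is deprotonated first, the second equivalent of base forms the ring enolate, and the reactive propargylic bromide enters anti to the tert-butyl group in place of the former hydrogen, which sets the quaternary C13 as R with overall retention.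

Step 16
Reactants: 21 C13-alkylated dioxolanone acid
Product: 23 (4R)-4-hydroxy-4-[(4R)-4-methyl-6-(2,6,6-trimethylcyclohex-1-en-1-yl)hex-2-yn-1-yl]oxolan-2-one, via dihydroxy acid 22 (not isolated)
Conditions: LiEt3BH (5 equiv), THF, 0 °C to rt; then 1 M HCl, rt
Reagents that add atoms: none
Why: Chemoselective hydride reduction, in which LiEt3BH only deprotonates the carboxylic acid (its lithium salt is inert) but reduces the acylal-type dioxolanone carbonyl (C16) fully to the carbinol with release of the pivalaldehyde unit, and acidification lets the C16 hydroxyl lactonise onto C15 to close ring D without touching C13.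

Step 17
Reactants: 23 (4R)-4-hydroxy-4-[(4R)-4-methyl-6-(2,6,6-trimethylcyclohex-1-en-1-yl)hex-2-yn-1-yl]oxolan-2-one
Product: 25 seco-ring-B spiro lactone C9 methyl ketal (8R,13R; both C9 epimers), via spiro dihydrofuran 24 (not isolated)
Conditions: Ph3PAuNTf2 (3 mol%), MeOH–CH2Cl2, 0 °C to rt; Et3N quench
Reagents that add atoms: methanol, CO
Why: Gold-catalysed cycloisomerisation–hydroalkoxylation of a homopropargylic alcohol, in which π-activation of the alkyne by the cationic monovalent gold complex lets the C13 hydroxyl add 5-endo-dig to C9 (the 4-exo mode is strained), which closes ring C, and methanol then adds to the enol ether to give the ketal as an inconsequential C9 mixture.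

Step 18
Reactants: 25 seco-ring-B spiro lactone C9 methyl ketal
Product: 28 (8R,9R,10S,13R)-9α,13-epoxylabd-5-en-15,16-olide, via cyclic oxocarbenium ion 26 (not isolated), via tertiary C5 cation 27 (not isolated)
Conditions: SnCl4 (2.5 equiv), CH2Cl2, −78 to −40 °C; aq. NaHCO3
Reagents that add atoms: none
Why: SnCl4 pulls the methoxy group off C9 of either ketal epimer to give the planar five-membered oxocarbenium ion 26, C10 of the electron-rich C5=C10 alkene bonds to C9, and the tertiary C5 cation 27, which has no hydrogen on C4 or C10, sheds a C6 proton to leave the C5=C6 alkene. The closest known type is the Prins (ketal-initiated cation–olefin) cyclisation of oxocarbenium ions onto tri- and tetrasubstituted alkenes, as in acid cyclisations of dihydro-β-ionone derivatives, here at its demanding end because two fully substituted carbons are joined. Ring B closes 6-endo-trig with respect to the alkene through a chair, and bonding at C10 instead of C5 is secured because the 5-exo path would have to build a spiro quaternary C5 directly beside the C4 gem-dimethyl carbon. C10 (S) is controlled by C8: the ring-A geometry of the alkene forces C20 axial and C1 equatorial on the new ring, so the fixed 8R methyl group takes the equatorial site to avoid a 1,3-diaxial contact with C20, and this choice selects the alkene face. C9 (R) is controlled by the rotamer about C8–C9 in that chair, the face of 26 being attacked that leaves the small ring oxygen axial (α, anti to C20) and the larger C11 methylene equatorial, while C13 is only a spectator. The step needs cyclisation to win over proton loss and over ring-C opening: no amine base is added, so the endocyclic enol ether 24 from loss of a C11 proton is re-protonated and re-enters, the exocyclic C8=C9 enol ether that would erase C8 is the less accessible isomer, and the low temperature holds back loss of a C14 proton with expulsion of the C13–O bond.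

Step 19
Reactants: 28 (8R,9R,10S,13R)-9α,13-epoxylabd-5-en-15,16-olide
Product: 30 6α-hydroxy-9α,13R-epoxy-5α-labdan-15,16-olide, via 6α-alkylborane 29 (not isolated)
Conditions: BH3·THF (4 equiv), THF, 0 °C to rt; then NaBO3·4H2O, H2O, rt
Reagents that add atoms: sodium perborate, [Na+].[Na+].O[B-]1(O)OO[B-](O)(O)OO1
Why: Hydroboration–oxidation, in which syn addition of H and B to the trisubstituted alkene places boron on the less substituted C6 and comes from the α face, away from the axial C10 and C4β methyl groups, which sets 5α-H (5S) and 6α-OH, while perborate replaces alkaline peroxide to spare the lactone.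

Step 20
Reactants: 30 6α-hydroxy-9α,13R-epoxy-5α-labdan-15,16-olide
Product: 31 6-oxo-9α,13R-epoxy-5α-labdan-15,16-olide
Conditions: Dess–Martin periodinane, NaHCO3, CH2Cl2, rt
Reagents that add atoms: none
Why: Dess–Martin oxidation of the hindered equatorial alcohol gives the 6-ketone without epimerising C5, whose trans ring fusion is in any case the stable one, and would also return to the lactone any lactol formed by partial reduction of ring D in step 19.

Step 21
Reactants: 31 6-oxo-9α,13R-epoxy-5α-labdan-15,16-olide
Product: 32 6-(trimethylsilyloxy)-9α,13R-epoxy-5α-labd-6-en-15,16-olide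
Conditions: TMSOTf, Et3N, CH2Cl2, −20 to 0 °C
Reagents that add atoms: trimethylsilyl triflate, C[Si](C)(C)OS(=O)(=O)C(F)(F)F
Why: Soft enolisation (silyl triflate and tertiary amine) converts the ketone rather than the less reactive lactone into its silyl enol ether and goes toward C7, because the C5–H is buried between two quaternary carbons and a C5=C6 enol ether would suffer allylic strain against the C4 methyl groups, and it avoids the lactone enolate that a lithium amide could form.

Step 22
Reactants: 32 6-(trimethylsilyloxy)-9α,13R-epoxy-5α-labd-6-en-15,16-olide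
Product: 35 7α-hydroxy-6-oxo-9α,13R-epoxy-5α-labdan-15,16-olide, via silyloxy epoxide 33 (not isolated), via 7α-silyloxy ketone 34 (not isolated)
Conditions: mCPBA, NaHCO3, CH2Cl2, −20 to 0 °C; then 1 M HCl, THF, 0 °C
Reagents that add atoms: 3-chloroperbenzoic acid, OOC(=O)c1cccc(Cl)c1
Why: Rubottom oxidation, in which the peracid epoxidises the electron-rich enol ether from the α face, opposite the C10 and C4β methyl groups, the silyloxy epoxide opens with silyl migration, and dilute acid removes silicon to give the axial 7α-ketol.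

Step 23
Reactants: 35 7α-hydroxy-6-oxo-9α,13R-epoxy-5α-labdan-15,16-olide
Product: 36 7β-hydroxy-6-oxo-9α,13R-epoxy-5α-labdan-15,16-olide (5S,7R,8R,9R,10S,13R; CNP0291402.1)
Conditions: DBU (0.5 equiv), degassed toluene, rt to 40 °C
Reagents that add atoms: none
Why: Base-catalysed ketol epimerisation through the C6–C7 enediolate (Lobry de Bruyn–van Ekenstein type equilibration) should move the axial 7α-hydroxyl, which is 1,3-diaxial to the 9α-oxygen, to the equatorial 7β-site hydrogen-bonded to the C6 carbonyl, the amidine being too weak to enolise the ring-D lactone to a useful extent so that C13–O holds, and C5 staying in its preferred trans fusion.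

## Compound list

1 | β-cyclocitral (2,6,6-trimethylcyclohex-1-ene-1-carbaldehyde) | CC1=C(C=O)C(C)(C)CCC1 | starting material
2 | β-cyclogeraniol, (2,6,6-trimethylcyclohex-1-en-1-yl)methanol | CC1=C(CO)C(C)(C)CCC1 | intermediate
3 | β-cyclogeranyl bromide, 2-(bromomethyl)-1,3,3-trimethylcyclohex-1-ene | CC1=C(CBr)C(C)(C)CCC1 | intermediate
4 | β-cyclogeranyl phenyl sulfone | CC1=C(CS(=O)(=O)c2ccccc2)C(C)(C)CCC1 | intermediate
5 | methyl (S)-3-hydroxy-2-methylpropanoate | C[C@@H](CO)C(=O)OC | starting material
6 | methyl (S)-3-(tert-butyldimethylsilyloxy)-2-methylpropanoate | C[C@@H](CO[Si](C)(C)C(C)(C)C)C(=O)OC | intermediate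
7 | (R)-3-(tert-butyldimethylsilyloxy)-2-methylpropan-1-ol | C[C@@H](CO[Si](C)(C)C(C)(C)C)CO | intermediate
8 | (S)-tert-butyl(3-iodo-2-methylpropoxy)dimethylsilane | C[C@@H](CO[Si](C)(C)C(C)(C)C)CI | intermediate
9 | α-lithio β-cyclogeranyl phenyl sulfone (not isolated) | [Li]C(C1=C(C)CCCC1(C)C)S(=O)(=O)c1ccccc1 | intermediate
10 | tert-butyldimethylsilyl ether of (2R)-2-methyl-4-(phenylsulfonyl)-4-(2,6,6-trimethylcyclohex-1-en-1-yl)butan-1-ol, both epimers at the sulfonyl carbon (C6) | C[C@@H](CO[Si](C)(C)C(C)(C)C)CC(C1=C(C)CCCC1(C)C)S(=O)(=O)c1ccccc1 | intermediate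
11 | tert-butyldimethylsilyl ether of (2R)-2-methyl-4-(2,6,6-trimethylcyclohex-1-en-1-yl)butan-1-ol | C[C@@H](CO[Si](C)(C)C(C)(C)C)CCC1=C(C)CCCC1(C)C | intermediate
12 | (2R)-2-methyl-4-(2,6,6-trimethylcyclohex-1-en-1-yl)butan-1-ol | C[C@@H](CO)CCC1=C(C)CCCC1(C)C | intermediate
13 | (2R)-2-methyl-4-(2,6,6-trimethylcyclohex-1-en-1-yl)butanal | C[C@@H](C=O)CCC1=C(C)CCCC1(C)C | intermediate
14 | 2-[(3R)-5,5-dibromo-3-methylpent-4-en-1-yl]-1,3,3-trimethylcyclohex-1-ene | C[C@@H](C=C(Br)Br)CCC1=C(C)CCCC1(C)C | intermediate
15 | lithium acetylide of 2-[(3R)-3-methylpent-4-yn-1-yl]-1,3,3-trimethylcyclohex-1-ene (not isolated) | C[C@@H](C#C[Li])CCC1=C(C)CCCC1(C)C | intermediate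
16 | (4R)-4-methyl-6-(2,6,6-trimethylcyclohex-1-en-1-yl)hex-2-yn-1-ol | C[C@@H](C#CCO)CCC1=C(C)CCCC1(C)C | intermediate
17 | 2-[(3R)-6-bromo-3-methylhex-4-yn-1-yl]-1,3,3-trimethylcyclohex-1-ene | C[C@@H](C#CCBr)CCC1=C(C)CCCC1(C)C | intermediate
18 | (R)-malic acid | OC(=O)C[C@@H](O)C(=O)O | starting material
19 | [(2R,4R)-2-tert-butyl-5-oxo-1,3-dioxolan-4-yl]acetic acid (cis) | CC(C)(C)[C@@H]1O[C@H](CC(=O)O)C(=O)O1 | intermediate
20 | dilithium enolate carboxylate of 19 (not isolated) | CC(C)(C)[C@@H]1OC(CC(=O)[O-])=C([O-])O1.[Li+].[Li+] | intermediate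
21 | {(2R,4R)-2-tert-butyl-4-[(4R)-4-methyl-6-(2,6,6-trimethylcyclohex-1-en-1-yl)hex-2-yn-1-yl]-5-oxo-1,3-dioxolan-4-yl}acetic acid | CC(C)(C)[C@@H]1O[C@](CC#C[C@H](C)CCC2=C(C)CCCC2(C)C)(CC(=O)O)C(=O)O1 | intermediate
22 | (3R,7R)-3-hydroxy-3-(hydroxymethyl)-7-methyl-9-(2,6,6-trimethylcyclohex-1-en-1-yl)non-5-ynoic acid (not isolated) | C[C@@H](C#CC[C@](O)(CO)CC(=O)O)CCC1=C(C)CCCC1(C)C | intermediate
23 | (4R)-4-hydroxy-4-[(4R)-4-methyl-6-(2,6,6-trimethylcyclohex-1-en-1-yl)hex-2-yn-1-yl]oxolan-2-one | C[C@@H](C#CC[C@]1(O)COC(=O)C1)CCC1=C(C)CCCC1(C)C | intermediate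
24 | (5R)-2-[(2R)-4-(2,6,6-trimethylcyclohex-1-en-1-yl)butan-2-yl]-1,7-dioxaspiro[4.4]non-2-en-8-one (not isolated) | C[C@@H](C2=CC[C@@]3(COC(=O)C3)O2)CCC1=C(C)CCCC1(C)C | intermediate
25 | (5R)-2-methoxy-2-[(2R)-4-(2,6,6-trimethylcyclohex-1-en-1-yl)butan-2-yl]-1,7-dioxaspiro[4.4]nonan-8-one, both epimers at the ketal carbon (C9) | C[C@@H](C2(OC)CC[C@@]3(COC(=O)C3)O2)CCC1=C(C)CCCC1(C)C | intermediate
26 | C9 cyclic oxocarbenium ion from 25 (not isolated) | C[C@@H](C2=[O+][C@]3(COC(=O)C3)CC2)CCC1=C(C)CCCC1(C)C | intermediate
27 | tertiary C5 cation of the closed skeleton (not isolated) | C[C@@H]1CC[C+]2C(C)(C)CCC[C@]2(C)[C@@]12CC[C@@]1(COC(=O)C1)O2 | intermediate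
28 | (8R,9R,10S,13R)-9α,13-epoxylabd-5-en-15,16-olide (8α-methyl, 10β-methyl) | C[C@@H]1CC=C2C(C)(C)CCC[C@]2(C)[C@@]12CC[C@@]1(COC(=O)C1)O2 | intermediate
29 | 6α-boryl-9α,13R-epoxy-5α-labdan-15,16-olide (not isolated) | C[C@@H]1C[C@H](B)[C@H]2C(C)(C)CCC[C@]2(C)[C@@]12CC[C@@]1(COC(=O)C1)O2 | intermediate
30 | (5S,6S,8R,9R,10S,13R)-6α-hydroxy-9α,13-epoxylabdan-15,16-olide | C[C@@H]1C[C@H](O)[C@H]2C(C)(C)CCC[C@]2(C)[C@@]12CC[C@@]1(COC(=O)C1)O2 | intermediate
31 | (5S,8R,9R,10S,13R)-6-oxo-9α,13-epoxylabdan-15,16-olide | C[C@@H]1CC(=O)[C@H]2C(C)(C)CCC[C@]2(C)[C@@]12CC[C@@]1(COC(=O)C1)O2 | intermediate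
32 | 6-(trimethylsilyloxy)-9α,13R-epoxy-5α-labd-6-en-15,16-olide | C[C@@H]1C=C(O[Si](C)(C)C)[C@H]2C(C)(C)CCC[C@]2(C)[C@@]12CC[C@@]1(COC(=O)C1)O2 | intermediate
33 | 6α,7α-epoxy-6β-(trimethylsilyloxy)-9α,13R-epoxy-5α-labdan-15,16-olide (not isolated) | C[C@@H]1[C@@H]3O[C@]3(O[Si](C)(C)C)[C@H]2C(C)(C)CCC[C@]2(C)[C@@]12CC[C@@]1(COC(=O)C1)O2 | intermediate
34 | 7α-(trimethylsilyloxy)-6-oxo-9α,13R-epoxy-5α-labdan-15,16-olide (not isolated) | C[C@@H]1[C@H](O[Si](C)(C)C)C(=O)[C@H]2C(C)(C)CCC[C@]2(C)[C@@]12CC[C@@]1(COC(=O)C1)O2 | intermediate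
35 | (5S,7S,8R,9R,10S,13R)-7α-hydroxy-6-oxo-9α,13-epoxylabdan-15,16-olide | C[C@@H]1[C@H](O)C(=O)[C@H]2C(C)(C)CCC[C@]2(C)[C@@]12CC[C@@]1(COC(=O)C1)O2 | intermediate
36 | (5S,7R,8R,9R,10S,13R)-7β-hydroxy-6-oxo-9α,13-epoxylabdan-15,16-olide (CNP0291402.1) | C[C@@H]1[C@@H](O)C(=O)[C@H]2C(C)(C)CCC[C@]2(C)[C@@]12CC[C@@]1(COC(=O)C1)O2 | target

## Step count

Total step count: 23.
Longest linear sequence: 19 steps (5 to 36: steps 4–13 and 15–23).

## Steps most likely to fail

**Step 18.** The bond joins two fully substituted carbons, so cyclisation may be slower than three competing processes.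
- Proton loss from the oxocarbenium ion toward C8 would scramble C8.
- Lewis-acid-assisted loss of a C14 proton with cleavage of the C13–O bond would open ring C irreversibly.
- Methyl migration in the C5 cation could occur before proton loss.

The fallback sets out from 25 and comes back at 28. It keeps the C9–C10 bond but changes the electrophile and the order of ring closure.
- Deprotonation of the lactone of 25 with LiHMDS (THF, −78 to −20 °C) deliberately opens ring C by E1cB loss of the ketal oxygen and collapse of the hemiketal anion. This gives the keto butenolide F1.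
- An intramolecular carbonyl-ene reaction of the C9 ketone with the C5=C10 alkene and a C6 hydrogen under MeAlCl2 (CH2Cl2, −78 to 0 °C) should close ring B through the same chair with the C8 methyl equatorial. This gives the 9α-hydroxy-5-ene butenolide F2.
- Oxa-Michael addition of the 9α-hydroxyl to C13 (DBU, toluene) then closes ring C. It gives 28 beside the C13 epimer of the key product F3, which is separated and resubmitted to the base.

**Step 23.** Four processes may interfere with the equilibration.
- Enolisation of the axial ketol may be slow, because its C7–H is equatorial.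
- The common enediolate may be reprotonated at C6, which transposes the ketol to the 7-ketone and exposes C8.
- Traces of air may oxidise the enediolate.
- Prolonged exposure to base may start retro-oxa-Michael opening at ring D and scramble C13.

The fallback sets out from 28 and comes back at 36 without any basic step.
- Allylic oxidation at C7, the only allylic C–H position (CrO3, 3,5-dimethylpyrazole, CH2Cl2, −20 °C), gives the 5-en-7-one F4.
- Luche reduction (NaBH4, CeCl3·7H2O, MeOH, −40 °C) with axial hydride delivery should give the 7β-allylic alcohol F5.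
- Silylation (TESOTf, 2,6-lutidine, CH2Cl2) gives the triethylsilyl ether F6.
- Hydroboration–oxidation as in step 19 places boron on C6 from the α face and gives the 6α-alcohol F7.
- Dess–Martin oxidation gives the 7β-silyloxy 6-ketone F8.
- HF·pyridine in THF releases 36.

**Step 17.** Three processes may compete.
- The alkyne and the ring-A alkene form a 1,6-enyne, so the alkene may compete with the hydroxyl for the gold-activated alkyne (cycloisomerisation or methoxycyclisation).
- Methanol may add intermolecularly with the wrong regiochemistry.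
- Adventitious acid may equilibrate the ketal through the exocyclic enol ether and erode C8.

The fallback sets out from 23 and comes back at 25 without π-acid activation.
- Silylation of the tertiary alcohol (Me2SiHCl, Et3N, DMAP, CH2Cl2) gives the dimethylsilyl ether F9.
- Intramolecular 6-endo-dig hydrosilylation catalysed by [Cp*Ru(MeCN)3]PF6 (CH2Cl2, rt) places silicon on C9 and gives the cyclic vinylsiloxane F10.
- Tamao–Fleming oxidation (H2O2, KF, KHCO3, THF–MeOH) gives the γ-hydroxy ketone F11, in equilibrium with its hemiketal.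
- HC(OMe)3, PPTS and MeOH at rt convert it into 25.

## Further compounds

F1 | step 18 | keto butenolide, 4-[(4R)-4-methyl-3-oxo-6-(2,6,6-trimethylcyclohex-1-en-1-yl)hexyl]furan-2(5H)-one | C[C@@H](C(=O)CCC1=CC(=O)OC1)CCC1=C(C)CCCC1(C)C
F2 | step 18 | 9α-hydroxy-5-ene butenolide, (8R,9R,10S)-9α-hydroxylabda-5,13-dien-15,16-olide | C[C@@H]1CC=C2C(C)(C)CCC[C@]2(C)[C@@]1(O)CCC1=CC(=O)OC1
F3 | step 18 | C13 epimer of the key product, (8R,9R,10S,13S)-9α,13-epoxylabd-5-en-15,16-olide | C[C@@H]1CC=C2C(C)(C)CCC[C@]2(C)[C@@]12CC[C@]1(COC(=O)C1)O2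
F4 | step 23 | 5-en-7-one, 7-oxo-9α,13R-epoxylabd-5-en-15,16-olide | C[C@@H]1C(=O)C=C2C(C)(C)CCC[C@]2(C)[C@@]12CC[C@@]1(COC(=O)C1)O2
F5 | step 23 | 7β-allylic alcohol, 7β-hydroxy-9α,13R-epoxylabd-5-en-15,16-olide | C[C@@H]1[C@@H](O)C=C2C(C)(C)CCC[C@]2(C)[C@@]12CC[C@@]1(COC(=O)C1)O2
F6 | step 23 | triethylsilyl ether, 7β-(triethylsilyloxy)-9α,13R-epoxylabd-5-en-15,16-olide | C[C@@H]1[C@@H](O[Si](CC)(CC)CC)C=C2C(C)(C)CCC[C@]2(C)[C@@]12CC[C@@]1(COC(=O)C1)O2
F7 | step 23 | 6α-alcohol, 6α-hydroxy-7β-(triethylsilyloxy)-9α,13R-epoxy-5α-labdan-15,16-olide | C[C@@H]1[C@@H](O[Si](CC)(CC)CC)[C@H](O)[C@H]2C(C)(C)CCC[C@]2(C)[C@@]12CC[C@@]1(COC(=O)C1)O2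
F8 | step 23 | 7β-silyloxy 6-ketone, 6-oxo-7β-(triethylsilyloxy)-9α,13R-epoxy-5α-labdan-15,16-olide | C[C@@H]1[C@@H](O[Si](CC)(CC)CC)C(=O)[C@H]2C(C)(C)CCC[C@]2(C)[C@@]12CC[C@@]1(COC(=O)C1)O2
F9 | step 17 | dimethylsilyl ether of 23 | C[C@@H](C#CC[C@]1(O[SiH](C)C)COC(=O)C1)CCC1=C(C)CCCC1(C)C
F10 | step 17 | cyclic vinylsiloxane (six-membered 1,2-oxasiline spiro-fused to ring D at C13, silicon on C9) | C[C@@H](C1=CC[C@@]2(COC(=O)C2)O[Si]1(C)C)CCC1=C(C)CCCC1(C)C
F11 | step 17 | γ-hydroxy ketone, (4R)-4-hydroxy-4-[(4R)-4-methyl-3-oxo-6-(2,6,6-trimethylcyclohex-1-en-1-yl)hexyl]oxolan-2-one | C[C@@H](C(=O)CC[C@]1(O)COC(=O)C1)CCC1=C(C)CCCC1(C)C
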